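## Retrosynthetic overview

1. C4–C4a (ring C) is cut last: the flavanone comes from the open-chain (S)-3-aryloxy-3-arylpropanoic acid 17 by an intramolecular C–H acylation of ring A under buffered, non-protic conditions.
2. Enabling feature: on ring A, C4a is the only unsubstituted carbon ortho to O1 (the other ortho carbon, C8, carries the prenyl group), and it is ortho to O1 and O5 and para to O7, so a three-atom acyl tether on O1 can only acylate there.
3. O1–C2 and the S centre: iridium-catalysed asymmetric allylic etherification of phenol 7 with cinnamyl carbonate 11; the vinyl group is then turned into C3–C4 (hydroboration, oxidation to the acid).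
4. Ring A comes from phloroglucinol (bis-silylated); the C8 prenyl group is set by O-(1,1-dimethylallyl)ation and aromatic Claisen rearrangement onto one of two equivalent ortho carbons. Ring B comes from methyl p-coumarate and carries the 4'-O-prenyl ether from the start.
5. Order of rings: A and B are bought as arenes; ring C is the only ring formed (step 11); desilylation ends the route.

Key step: step 11

Remark: the sense of induction in step 8 is assigned by analogy with other heteroatom nucleophiles and cinnamyl carbonates; if the R ether formed instead, the (Ra,Rc,Rc) ligand would be used.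

## Route

Step 1
Reactants: 1 phloroglucinol (benzene-1,3,5-triol)
Product: 2 3,5-bis(triisopropylsilyloxy)phenol
Conditions: TIPSCl (2.0 equiv), imidazole, DMF, 0 °C to rt; chromatography, mono- and tris-silyl ethers recycled
Reagents that add atoms: chlorotri(propan-2-yl)silane (TIPSCl), CC(C)[Si](Cl)(C(C)C)C(C)C
Why: Statistical O-silylation (silyl ether formation) of the threefold-symmetric triol should give the bis-silyl ether as the main component at two equivalents of silyl chloride, and the bulky silyl groups are chosen to survive the phenoxide, borane, oxidant and triflating conditions used later.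

Step 2
Reactants: 3 2-methylbut-3-en-2-ol
Product: 5 methyl 2-methylbut-3-en-2-yl carbonate, via lithium 2-methylbut-3-en-2-olate 4 (not isolated)
Conditions: n-BuLi, THF, −78 °C; then ClCO2Me, −78 °C to rt
Reagents that add atoms: methyl chloroformate, COC(=O)Cl
Why: O-acylation of the lithium alkoxide of a tertiary allylic alcohol by a chloroformate (carbonate formation) is the standard entry to tertiary allylic carbonates.

Step 3
Reactants: 2 3,5-bis(triisopropylsilyloxy)phenol; 5 methyl 2-methylbut-3-en-2-yl carbonate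
Product: 6 1-(2-methylbut-3-en-2-yloxy)-3,5-bis(triisopropylsilyloxy)benzene
Conditions: Pd(PPh3)4 (3 mol%), THF, 0 °C to rt
Reagents that add atoms: none
Why: Tsuji–Trost O-allylation, in which the phenol (deprotonated by the methoxide released on decarboxylation) attacks the more substituted terminus of the 1,1-dimethylallyl palladium complex under kinetic control, should give the tertiary aryl ether.

Step 4
Reactants: 6 1-(2-methylbut-3-en-2-yloxy)-3,5-bis(triisopropylsilyloxy)benzene
Product: 7 2-(3-methylbut-2-enyl)-3,5-bis(triisopropylsilyloxy)phenol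
Conditions: toluene, 110 °C, sealed tube
Reagents that add atoms: none
Why: Aromatic Claisen rearrangement of the 1,1-dimethylallyl ether should deliver the linear prenyl group to an ortho carbon, and because the two ortho carbons of 6 are equivalent by symmetry a single regioisomer is expected, with the prenyl group (future C8) between the free phenol (future O1) and one silyloxy group (future O7).

Step 5
Reactants: 8 methyl (E)-3-(4-hydroxyphenyl)prop-2-enoate (methyl p-coumarate)
Product: 9 methyl (E)-3-[4-(3-methylbut-2-enyloxy)phenyl]prop-2-enoate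
Conditions: prenyl bromide, K2CO3, acetone, reflux
Reagents that add atoms: 1-bromo-3-methylbut-2-ene (prenyl bromide), CC(C)=CCBr
Why: Williamson ether synthesis on the phenoxide should install the 4'-O-prenyl ether at the outset, where no other nucleophilic site competes.

Step 6
Reactants: 9 methyl (E)-3-[4-(3-methylbut-2-enyloxy)phenyl]prop-2-enoate
Product: 10 (E)-3-[4-(3-methylbut-2-enyloxy)phenyl]prop-2-en-1-ol
Conditions: i-Bu2AlH (2.5 equiv), CH2Cl2, −78 °C; aq. potassium sodium tartrate
Reagents that add atoms: none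
Why: 1,2-Reduction of the enoate by i-Bu2AlH should give the allylic alcohol with the E alkene unchanged.

Step 7
Reactants: 10 (E)-3-[4-(3-methylbut-2-enyloxy)phenyl]prop-2-en-1-ol
Product: 11 methyl (E)-3-[4-(3-methylbut-2-enyloxy)phenyl]prop-2-enyl carbonate
Conditions: ClCO2Me, pyridine, CH2Cl2, 0 °C
Reagents that add atoms: methyl chloroformate, COC(=O)Cl
Why: Acylation of the primary allylic alcohol by a chloroformate (carbonate formation) should give the linear allylic carbonate needed for iridium catalysis.

Step 8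
Reactants: 7 2-(3-methylbut-2-enyl)-3,5-bis(triisopropylsilyloxy)phenol; 11 methyl (E)-3-[4-(3-methylbut-2-enyloxy)phenyl]prop-2-enyl carbonate
Product: 13 1-{[(1S)-1-[4-(3-methylbut-2-enyloxy)phenyl]prop-2-enyl]oxy}-2-(3-methylbut-2-enyl)-3,5-bis(triisopropylsilyloxy)benzene, via lithium phenoxide 12 (not isolated)
Conditions: LiN(SiMe3)2 (1.0 equiv), THF, 0 °C; then 11 (1.2 equiv), [Ir(cod)Cl]2 (2 mol%), (Sa,Sc,Sc)-O,O'-(1,1'-binaphthalene-2,2'-diyl)-N,N-bis(1-phenylethyl)phosphoramidite (4 mol%, pre-activated with n-PrNH2), THF, rt to 40 °C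
Reagents that add atoms: none
Why: Iridium-catalysed asymmetric allylic etherification of a cinnamyl carbonate with a lithium aryloxide should give the branched 1-arylallyl aryl ether, the cyclometalated iridium–phosphoramidite complex controlling both the branched regiochemistry and the face of attack, so that the future C2 centre is set as S by the (Sa,Sc,Sc) ligand.

Step 9
Reactants: 13 the (S)-1-arylallyl aryl ether
Product: 15 (3S)-3-[2-(3-methylbut-2-enyl)-3,5-bis(triisopropylsilyloxy)phenoxy]-3-[4-(3-methylbut-2-enyloxy)phenyl]propan-1-ol, via B-alkyl-9-borabicyclo[3.3.1]nonane adduct 14 (not isolated)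
Conditions: 9-BBN (1.5 equiv), THF, 0 °C to rt; then NaBO3·4H2O, H2O, rt
Reagents that add atoms: sodium perborate tetrahydrate (NaBO3·4H2O), [Na+].[O-]OB=O
Why: Anti-Markovnikov hydroboration–oxidation with the bulky 9-BBN should select the monosubstituted vinyl group over the two trisubstituted prenyl alkenes, the perborate oxidation is mild enough for aryl silyl ethers, and the stereocentre is not touched.

Step 10
Reactants: 15 the (3S)-propan-1-ol
Product: 17 (3S)-3-[2-(3-methylbut-2-enyl)-3,5-bis(triisopropylsilyloxy)phenoxy]-3-[4-(3-methylbut-2-enyloxy)phenyl]propanoic acid, via aldehyde 16 (not isolated)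
Conditions: TEMPO (20 mol%), PhI(OAc)2 (2.2 equiv), MeCN–CH2Cl2–H2O, rt
Reagents that add atoms: water, O
Why: Oxoammonium-mediated (TEMPO/PhI(OAc)2) oxidation of the primary alcohol through the aldehyde hydrate should give the acid under weakly acidic, chlorine-free conditions that leave the prenyl alkenes, the electron-rich ring A and the benzylic ether intact.

Step 11
Reactants: 17 the (3S)-propanoic acid
Product: 19 (2S)-8-(3-methylbut-2-enyl)-2-[4-(3-methylbut-2-enyloxy)phenyl]-5,7-bis(triisopropylsilyloxy)chroman-4-one, via mixed carboxylic triflic anhydride 18 (not isolated)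
Conditions: Tf2O (1.1 equiv), 2,6-di-tert-butyl-4-methylpyridine (2.5 equiv), CH2Cl2, −78 to −40 °C; aq. NaHCO3
Reagents that add atoms: none
Why: Triflic anhydride converts the carboxyl group of 17 into the mixed anhydride 18 (an acyl triflate in equilibrium with the acylium ion), C4a of ring A attacks its carbonyl carbon, and the hindered pyridine removes the proton from the Wheland intermediate; the closest known reaction type is the intramolecular Friedel–Crafts acylation of 3-aryloxypropanoic acids to chroman-4-ones through mixed anhydrides. Ring C closes by a 6-exo-trig acyl substitution in which the C4a–C8a bond of the arene lies inside the new ring. No new stereocentre is formed, and C2 is not a reacting centre, so its S configuration should be carried through as long as the C2–O1 benzylic ether does not ionise, which the low temperature and the buffered, non-protic medium are chosen to prevent. The step needs site selectivity for C4a over the ortho carbon of ring B (which would give an indanone); the substrate secures it because C4a is the only free position on ring A that the tether from O1 can reach and is activated by O1 and O5 (ortho) and O7 (para), whereas the ring B ortho carbon is meta to its only oxygen.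

Step 12
Reactants: 19 the bis-silylated (2S)-flavanone
Product: 20 (2S)-5,7-dihydroxy-8-(3-methylbut-2-enyl)-2-[4-(3-methylbut-2-enyloxy)phenyl]chroman-4-one (CNP0558191.1)
Conditions: Bu4NF (2.5 equiv), AcOH (2.5 equiv), THF, 0 °C
Reagents that add atoms: none
Why: Fluoride-mediated cleavage of the two aryl silyl ethers should free both phenols, and the acetic acid buffer keeps the medium from becoming basic enough for retro-oxa-Michael opening of ring C, so the S configuration at C2 is kept.

## Compound list

1 | phloroglucinol (benzene-1,3,5-triol) | Oc1cc(O)cc(O)c1 | starting material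
2 | 3,5-bis(triisopropylsilyloxy)phenol | Oc1cc(O[Si](C(C)C)(C(C)C)C(C)C)cc(O[Si](C(C)C)(C(C)C)C(C)C)c1 | intermediate
3 | 2-methylbut-3-en-2-ol | C=CC(C)(C)O | starting material
4 | lithium 2-methylbut-3-en-2-olate | [Li+].[O-]C(C)(C)C=C | intermediate
5 | methyl 2-methylbut-3-en-2-yl carbonate | COC(=O)OC(C)(C)C=C | intermediate
6 | 1-(2-methylbut-3-en-2-yloxy)-3,5-bis(triisopropylsilyloxy)benzene | C=CC(C)(C)Oc1cc(O[Si](C(C)C)(C(C)C)C(C)C)cc(O[Si](C(C)C)(C(C)C)C(C)C)c1 | intermediate
7 | 2-(3-methylbut-2-enyl)-3,5-bis(triisopropylsilyloxy)phenol | CC(C)=CCc1c(O)cc(O[Si](C(C)C)(C(C)C)C(C)C)cc1O[Si](C(C)C)(C(C)C)C(C)C | intermediate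
8 | methyl (E)-3-(4-hydroxyphenyl)prop-2-enoate | COC(=O)/C=C/c1ccc(O)cc1 | starting material
9 | methyl (E)-3-[4-(3-methylbut-2-enyloxy)phenyl]prop-2-enoate | COC(=O)/C=C/c1ccc(OCC=C(C)C)cc1 | intermediate
10 | (E)-3-[4-(3-methylbut-2-enyloxy)phenyl]prop-2-en-1-ol | OC/C=C/c1ccc(OCC=C(C)C)cc1 | intermediate
11 | methyl (E)-3-[4-(3-methylbut-2-enyloxy)phenyl]prop-2-enyl carbonate | COC(=O)OC/C=C/c1ccc(OCC=C(C)C)cc1 | intermediate
12 | lithium 2-(3-methylbut-2-enyl)-3,5-bis(triisopropylsilyloxy)phenoxide | [Li+].[O-]c1cc(O[Si](C(C)C)(C(C)C)C(C)C)cc(O[Si](C(C)C)(C(C)C)C(C)C)c1CC=C(C)C | intermediate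
13 | 1-{[(1S)-1-[4-(3-methylbut-2-enyloxy)phenyl]prop-2-enyl]oxy}-2-(3-methylbut-2-enyl)-3,5-bis(triisopropylsilyloxy)benzene | CC(C)=CCOc1ccc([C@H](C=C)Oc2cc(O[Si](C(C)C)(C(C)C)C(C)C)cc(O[Si](C(C)C)(C(C)C)C(C)C)c2CC=C(C)C)cc1 | intermediate
14 | 9-{(3S)-3-[2-(3-methylbut-2-enyl)-3,5-bis(triisopropylsilyloxy)phenoxy]-3-[4-(3-methylbut-2-enyloxy)phenyl]propyl}-9-borabicyclo[3.3.1]nonane | CC(C)=CCOc1ccc([C@H](CCB3C4CCCC3CCC4)Oc2cc(O[Si](C(C)C)(C(C)C)C(C)C)cc(O[Si](C(C)C)(C(C)C)C(C)C)c2CC=C(C)C)cc1 | intermediate
15 | (3S)-3-[2-(3-methylbut-2-enyl)-3,5-bis(triisopropylsilyloxy)phenoxy]-3-[4-(3-methylbut-2-enyloxy)phenyl]propan-1-ol | CC(C)=CCOc1ccc([C@H](CCO)Oc2cc(O[Si](C(C)C)(C(C)C)C(C)C)cc(O[Si](C(C)C)(C(C)C)C(C)C)c2CC=C(C)C)cc1 | intermediate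
16 | (3S)-3-[2-(3-methylbut-2-enyl)-3,5-bis(triisopropylsilyloxy)phenoxy]-3-[4-(3-methylbut-2-enyloxy)phenyl]propanal | CC(C)=CCOc1ccc([C@H](CC=O)Oc2cc(O[Si](C(C)C)(C(C)C)C(C)C)cc(O[Si](C(C)C)(C(C)C)C(C)C)c2CC=C(C)C)cc1 | intermediate
17 | (3S)-3-[2-(3-methylbut-2-enyl)-3,5-bis(triisopropylsilyloxy)phenoxy]-3-[4-(3-methylbut-2-enyloxy)phenyl]propanoic acid | CC(C)=CCOc1ccc([C@H](CC(=O)O)Oc2cc(O[Si](C(C)C)(C(C)C)C(C)C)cc(O[Si](C(C)C)(C(C)C)C(C)C)c2CC=C(C)C)cc1 | intermediate
18 | (3S)-3-[2-(3-methylbut-2-enyl)-3,5-bis(triisopropylsilyloxy)phenoxy]-3-[4-(3-methylbut-2-enyloxy)phenyl]propanoic trifluoromethanesulfonic anhydride | CC(C)=CCOc1ccc([C@H](CC(=O)OS(=O)(=O)C(F)(F)F)Oc2cc(O[Si](C(C)C)(C(C)C)C(C)C)cc(O[Si](C(C)C)(C(C)C)C(C)C)c2CC=C(C)C)cc1 | intermediate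
19 | (2S)-8-(3-methylbut-2-enyl)-2-[4-(3-methylbut-2-enyloxy)phenyl]-5,7-bis(triisopropylsilyloxy)chroman-4-one | CC(C)=CCOc1ccc([C@@H]2CC(=O)c3c(O[Si](C(C)C)(C(C)C)C(C)C)cc(O[Si](C(C)C)(C(C)C)C(C)C)c(CC=C(C)C)c3O2)cc1 | intermediate
20 | (2S)-5,7-dihydroxy-8-(3-methylbut-2-enyl)-2-[4-(3-methylbut-2-enyloxy)phenyl]chroman-4-one (CNP0558191.1) | CC(C)=CCOc1ccc([C@@H]2CC(=O)c3c(O)cc(O)c(CC=C(C)C)c3O2)cc1 | target

## Step count and risks

Total step count: 12 steps.

Longest linear sequence: 8 steps (steps 1, 3, 4, 8, 9, 10, 11, 12 from phloroglucinol; the ring B branch, steps 5, 6, 7 and then 8 to 12, is equally long).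

Steps most likely to fail:

1. Step 11 (ring closure). The C2–O1 p-alkoxybenzylic ether may ionise under the triflating conditions, eroding the S configuration or cleaving the ether; the prenyl groups may be protonated; closure next to the bulky C5 silyloxy group may be slow enough for ketene formation and oligomerisation to compete. The fallback replaces the acylium-type electrophile by a chloroiminium ion. Setting out from acid 17, amide coupling (Me2NH·HCl, EDC·HCl, HOBt, i-Pr2NEt, CH2Cl2) would give (3S)-N,N-dimethyl-3-[2-(3-methylbut-2-enyl)-3,5-bis(triisopropylsilyloxy)phenoxy]-3-[4-(3-methylbut-2-enyloxy)phenyl]propanamide F1. A Vilsmeier–Haack-type cyclisation (POCl3, 2,6-lutidine, MeCN, 0 °C to rt) would close ring C at C4a as the cyclic (2S)-N,N-dimethylchroman-4-iminium salt F2, and aqueous NaOAc would hydrolyse it, coming back to the route at 19.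

2. Step 8 (asymmetric etherification). The ortho-substituted, electron-rich phenoxide may give poor branched-to-linear or facial selectivity, may react at carbon, or the product may re-ionise on the catalyst and drift to the linear ether. The fallback uses a copper allenylidene electrophile instead of an allyl iridium complex and sets out from phenol 7. 4-Hydroxybenzaldehyde would be O-prenylated (prenyl bromide, K2CO3, acetone) to 4-(3-methylbut-2-enyloxy)benzaldehyde F3. Addition of HC≡CMgBr (THF, 0 °C) would give racemic 1-[4-(3-methylbut-2-enyloxy)phenyl]prop-2-yn-1-ol F4, and acetylation (Ac2O, Et3N, DMAP) would give 1-[4-(3-methylbut-2-enyloxy)phenyl]prop-2-ynyl acetate F5. Copper-catalysed asymmetric propargylic etherification of 7 with F5 ((CuOTf)2·C6H6, the Ph-pybox enantiomer that leads to the S ether, i-Pr2NEt, THF) would give the (S)-propargylic aryl ether 1-{[(1S)-1-[4-(3-methylbut-2-enyloxy)phenyl]prop-2-ynyl]oxy}-2-(3-methylbut-2-enyl)-3,5-bis(triisopropylsilyloxy)benzene F6. Semi-hydrogenation (H2, Pd/CaCO3 poisoned by Pb(OAc)2, quinoline, EtOAc) would come back to the route at 13.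

3. Step 3 (O-(1,1-dimethylallyl)ation). The phenoxide may attack the less substituted allyl terminus, giving the linear prenyl ether that cannot deliver a linear C-prenyl group on rearrangement; the electron-rich ring may be allylated at carbon; the tertiary ether may re-ionise on palladium. The fallback builds the tertiary ether without an allyl-metal intermediate and sets out from phenol 2. Copper-catalysed propargylation with 3-chloro-3-methylbut-1-yne (CuCl2 cat., DBU, MeCN, 0 °C) would give 1-(2-methylbut-3-yn-2-yloxy)-3,5-bis(triisopropylsilyloxy)benzene F7, and semi-hydrogenation (H2, Pd/CaCO3 poisoned by Pb(OAc)2, quinoline, EtOAc) would come back to the route at 6.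

## Further compounds

F1 | step 11 | (3S)-N,N-dimethyl-3-[2-(3-methylbut-2-enyl)-3,5-bis(triisopropylsilyloxy)phenoxy]-3-[4-(3-methylbut-2-enyloxy)phenyl]propanamide | CC(C)=CCOc1ccc([C@H](CC(=O)N(C)C)Oc2cc(O[Si](C(C)C)(C(C)C)C(C)C)cc(O[Si](C(C)C)(C(C)C)C(C)C)c2CC=C(C)C)cc1
F2 | step 11 | (2S)-N,N-dimethyl-8-(3-methylbut-2-enyl)-2-[4-(3-methylbut-2-enyloxy)phenyl]-5,7-bis(triisopropylsilyloxy)chroman-4-iminium chloride | CC(C)=CCOc1ccc([C@@H]2CC(=[N+](C)C)c3c(O[Si](C(C)C)(C(C)C)C(C)C)cc(O[Si](C(C)C)(C(C)C)C(C)C)c(CC=C(C)C)c3O2)cc1.[Cl-]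
F3 | step 8 | 4-(3-methylbut-2-enyloxy)benzaldehyde | O=Cc1ccc(OCC=C(C)C)cc1
F4 | step 8 | 1-[4-(3-methylbut-2-enyloxy)phenyl]prop-2-yn-1-ol | C#CC(O)c1ccc(OCC=C(C)C)cc1
F5 | step 8 | 1-[4-(3-methylbut-2-enyloxy)phenyl]prop-2-ynyl acetate | CC(=O)OC(C#C)c1ccc(OCC=C(C)C)cc1
F6 | step 8 | 1-{[(1S)-1-[4-(3-methylbut-2-enyloxy)phenyl]prop-2-ynyl]oxy}-2-(3-methylbut-2-enyl)-3,5-bis(triisopropylsilyloxy)benzene | CC(C)=CCOc1ccc([C@H](C#C)Oc2cc(O[Si](C(C)C)(C(C)C)C(C)C)cc(O[Si](C(C)C)(C(C)C)C(C)C)c2CC=C(C)C)cc1
F7 | step 3 | 1-(2-methylbut-3-yn-2-yloxy)-3,5-bis(triisopropylsilyloxy)benzene | C#CC(C)(C)Oc1cc(O[Si](C(C)C)(C(C)C)C(C)C)cc(O[Si](C(C)C)(C(C)C)C(C)C)c1
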